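## The problem

Hansforester A is a linear tetraester in which five pieces are joined only through oxygen: an orsellinate (ring A), an (R)-3-hydroxybutanoate (unit 1), a 2,4-dihydroxy-6-[(R)-2-hydroxypropyl]benzoate (ring B), a second (R)-3-hydroxybutanoate (unit 2) and (R)-1-(3,5-dihydroxyphenyl)propan-2-ol (ring C). No carbon–carbon bond links the pieces, so the task is to make four ester bonds in a workable order and to build ring B, the only piece esterified at both ends. The four stereocentres are all secondary carbinol carbons of R configuration; ester links and methylene groups insulate them from one another, so none can direct another and each must come from the chiral pool or from a reagent. Two of the esters are β-acyloxy esters, which eliminate to crotonates (E1cB) with any moderately strong base, and the six phenols make the rings sensitive to oxidants and electrophiles, so the closing steps must be neutral. Two ester carbonyls are benzoates flanked by two ortho substituents (ring A: OH and CH3; ring B: OH and CH2), which resist ordinary acylation, and in ring B the side-chain hydroxyl is placed to lactonise onto this carboxyl to a dihydroisocoumarin. The feature that opens a way round both difficulties is the oxygen pattern of ring B: the ester carbon, C1, C2 and C3 are the four carbons of an acetoacetate, while C4, C5, C6, the side-chain CH2 and the carbinol carbon are C2 to C6 of a 6-methyl-5,6-dihydropyran-2-one whose ring oxygen is the carbinol oxygen. At the dihydro level of ring B the C1 ester is a β-keto ester that can change its alcohol through an acylketene, so the crowded benzoate never has to be made by acylation.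

## Retrosynthesis

**28 to 27.** The last operation should only unveil phenols. Base is excluded by the β-acyloxy esters and boron or aluminium halides by the four esters, which leaves hydrogenolysis of benzyl-type ethers; none of the esters is benzylic. The precursor is 27: the four phenols of rings A and C are benzyl ethers, O4 of ring B carries a benzyloxymethyl group, and the O2 phenol of ring B, hydrogen-bonded to its ester, stays free.

**27 to 26.** Ring B of 27 is taken back to its 5,6-dihydro form 26 (C2 ketone, hydrogens on C1, C5 and C6). Cutting the ring B ester of 27 directly would lead to a 2,6-disubstituted hydroxy acid that lactonises and can only be esterified by carboxylate alkylation. In 26 the same ester is a β-keto ester. The forward step must take two hydrogens from one ring in the presence of five benzylic ethers.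

**26 to 24 and 23.** The C1 carboxyl–oxygen bond is cut to the tert-butyl ester 24 and the alcohol 23, with acylketene 25 as the bond-forming species. Against cutting the unit 2–ring C ester first, this cut divides the molecule into two halves of similar size. The forward reaction must be neutral and hot, and the ring B side-chain oxygen must already be acylated, since a free hydroxyl there would trap the ketene as a bicyclic lactone.

**24 to 10 and 16.** The ester between unit 1 and the ring B carbinol is the only one of the four in which an unhindered acid meets an unhindered secondary alcohol, so it is cut to alcohol 10 and acid 16. The hindered orsellinate bond stays inside 16 and is made early on small molecules. One condition follows: the cyclic 1,3-dione must not be present as its free acidic enol, which a carbodiimide with DMAP would acylate at oxygen and carbon.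

**10 to 9.** Hence a mask: 10 is the O4 benzyloxymethyl enol ether of dione 9. A chloromethyl ether is preferred to a benzyl halide because it alkylates dione enolates at oxygen, and to a silyl group because 3-silyloxyenones pass their silyl group on to alcohols. After aromatisation the same group is a phenol ether that leaves in the final hydrogenolysis. The forward step must choose O4 over O2 and over the free carbinol.

**9 to 6 and 7.** Ring B of 9 is cut at C1–C6 and C3–C4. The first is a Michael bond from C2 of tert-butyl acetoacetate 7 to C4 of lactone 6; the second is a Claisen bond from the acetyl methyl of 7 to the lactone carbonyl, through adduct 8. A malonate-plus-enone cut would also give a dihydroresorcylate but would leave the carbinol to be introduced and protected separately. Here the lactone oxygen is the carbinol oxygen, so ring opening delivers the free hydroxyl and its stereocentre at once. The precursors have six and eight carbons, one stereocentre and no protecting group. The forward reaction must add through C2 and cyclise through C4 of the acetoacetate, and the liberated alkoxide must not attack the ring ester, hence tert-butyl.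

**6 to 4, then 1 and 2.** Lactone 6 is the Z-hydroxy enoate 5 closed on itself; 5 comes from ynoate 4 by semihydrogenation, and 4 from lithiated ethyl propiolate 3 (from 1) and (R)-propylene oxide 2 by bond formation at the epoxide CH2. The epoxide is inexpensive and its stereocentre is not touched.

**16 to 15, then 13 and 14; 13 to 12 to 11.** Acid 16 is tert-butyl ester 15 without its tert-butyl group. The orsellinate bond of 15 is cut at the alkyl C–O bond: carboxylate 13 displaces activated tert-butyl (S)-3-hydroxybutanoate 14 with inversion (Mitsunobu), which is indifferent to the two ortho substituents. Acid 13 follows from methyl orsellinate 11 through 12 by benzylation and saponification.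

**23 to 22, then 19 and 20; 19 to 17 and 2.** Alcohol 23 is taken back to acetoacetate 22, so that the unit 2 stereocentre is set by asymmetric hydrogenation and no hydroxy acid needs protection. Ester 22 comes from carbinol 19 and acetylketene 21, released from dioxinone 20. Carbinol 19 is cut at the aryl–CH2 bond to Grignard reagent 18 (from bromide 17) and the same epoxide 2.

## Roads not taken

**Alternative 1:** The cut is the C6–CH2 bond of ring B together with the lactone C–O bond. In the forward step 2,4-dimethoxybenzoic acid A2 is palladated at its only free ortho position under carboxylate direction (Pd(OAc)2), the aryl–palladium bond opens epoxide 2 at CH2, and the alkoxide closes onto the carboxyl to give (R)-6,8-dimethoxy-3-methylisochroman-1-one A1.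
- Merits: one catalytic step from two commercial compounds, unambiguous regiochemistry, configuration from the same epoxide, and a ring that is aromatic from the start.
- Weak points: A1 ties the carboxyl and carbinol of ring B together in exactly the δ-lactone the open form tends to re-form. After opening, the carbinol must be acylated and the di-ortho-substituted acid esterified by a secondary β-hydroxy ester, realistically only by carboxylate alkylation with inversion. The methyl ethers must be exchanged or cleaved by boron halides in the presence of four esters.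
- Comparison: this road is shorter to a ring B building block and needs no mask and no dehydrogenation. The chosen plan sets against it that 9 delivers the two functions already differentiated (free carbinol, exchangeable tert-butyl β-keto ester) and that the difficult ester is formed by ketene capture.

**Alternative 2:** The cut replaces the two ester oxygens on the ring B and ring C carbinol carbons by C–C bonds, giving diketone A4. In the forward step a peracid inserts oxygen twice, each (R)-1-arylpropan-2-yl group migrating with retention in preference to the primary CH2, to give hansforester A hexaacetate A3.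
- Merits: two ester bonds in one operation without any acylation, and a clear migratory preference.
- Weak points: A4 is a bis(β-acyloxy ketone), more prone to β-elimination than the esters of the target, and its two α-methyl ketone stereocentres can epimerise. The two hindered benzoate bonds still have to be made. The peracid requires deactivated rings, hence six acetates, whose removal competes with four alkyl esters and with elimination.
- Comparison: it is better in making two ester bonds at once. The chosen plan sets against it configurationally stable carbinol centres taken from 2, no oxidant stronger than DDQ, and a neutral final deprotection.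

**Alternative 3:** The cut is the C1–C6 bond of ring A. In the forward step the 3,5,7-trioxooctanoate A6 of the complete ring B–ring C alcohol cyclises by aldol attack of C2 on the C7 ketone and dehydrates to A5, hansforester A with rings B and C as benzyl ethers.
- Merits: the ring A ester is made from an aliphatic acyl donor before the arene exists, so there is no hindered acylation and no inversion, and ring A needs no protection. This is the same logic the chosen plan applies to ring B.
- Weak points: the aldol aromatisation needs base while both β-acyloxy esters are present. Triketo esters also close through oxygen to 4-hydroxy-2-pyranones, which would expel the whole ring B–ring C alcohol. Ring B, the harder ring, still has to be made another way.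
- Comparison: for ring A this road is arguably better than the Mitsunobu step of the chosen plan. The chosen plan accepts a conventional ring A, because orsellinate esters can be bought, and reserves the ester-before-arene idea for ring B, where no conventional answer exists.

Key step: step 3

Assumption (remark on the chemistry): C1 and C6 of ring B are formed in step 3 as a mixture and erased in step 14, so they are written without configuration; β-dicarbonyl compounds are drawn as keto tautomers.

## Route

Step 1
Reactants: 1 ethyl propiolate; 2 (R)-propylene oxide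
Product: 4 ethyl (R)-5-hydroxyhex-2-ynoate, via ethyl 3-lithiopropiolate 3 (not isolated)
Conditions: n-BuLi, THF, −78 °C; BF3·OEt2, then 2, −78 °C; aq. NH4Cl
Reagents that add atoms: none
Why: Alkynylation of an epoxide by a lithium acetylide under BF3 activation (Yamaguchi–Hirao type); attack at the unsubstituted CH2 leaves the stereocentre of 2 untouched, so 4 is R. The low temperature keeps the lithiopropiolate from self-condensation.

Step 2
Reactants: 4 ethyl (R)-5-hydroxyhex-2-ynoate
Product: 6 (R)-6-methyl-5,6-dihydro-2H-pyran-2-one, via ethyl (R,Z)-5-hydroxyhex-2-enoate 5 (not isolated)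
Conditions: H2 (1 atm), Pd/CaCO3 poisoned with Pb(OAc)2 (Lindlar catalyst), quinoline, EtOAc, rt; filter; TsOH·H2O (cat.), toluene, 80 °C
Reagents that add atoms: none
Why: Lindlar semihydrogenation gives the Z-enoate, whose hydroxyl is placed to close the six-membered lactone by acid-catalysed transesterification. The carbinol C–O bond is not broken, so the R configuration is kept.

Step 3
Reactants: 6 (R)-6-methyl-5,6-dihydro-2H-pyran-2-one; 7 tert-butyl acetoacetate
Product: 9 tert-butyl 6-[(2R)-2-hydroxypropyl]-2,4-dioxocyclohexane-1-carboxylate, via Michael adduct lactone 8 (not isolated)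
Conditions: 7 (1.1 equiv), NaOC(CH3)3 (1.05 equiv), t-BuOH/THF, rt then 70 °C; cold 1 M HCl to pH 3
Reagents that add atoms: none
Why: The sodium enolate of 7, formed at C2 as the most acidic position, adds to C4 of 6 and gives adduct 8 after proton transfer (C1–C6 bond of ring B). A small equilibrium share of the acetyl-methyl enolate of 8 then attacks the lactone carbonyl, and the bridged 2-oxabicyclo[3.3.1]nonane tetrahedral intermediate collapses with expulsion of the ring oxygen, forming the C3–C4 bond and freeing the carbinol. The released alkoxide deprotonates the new 1,3-dione, which drives the otherwise reversible sequence, and acidification returns 9. The closest known reaction is the Michael–Dieckmann (Michael–Claisen) annulation of acetoacetates with crotonates to dihydroresorcylates; here the ester acceptor is a lactone, so the leaving alkoxide stays in the molecule. The carbocycle closes in the 6-(enolexo)-exo-trig mode, which requires the C4 substituent of the lactone to be axial, as it is in the trans adduct with equatorial methyl. The two new ring stereocentres (C1, epimerisable, and C6) need no control because step 14 removes both, and the carbinol centre comes unchanged from 6 because only the acyl–oxygen bond breaks. The selectivity needed is regiochemical (Michael bond from C2, Claisen bond from C4 of the acetoacetate); it is secured by thermodynamic monoanion conditions and by the fact that only this pairing closes a six-membered ring. The tert-butyl ester resists the liberated alkoxide, so the bicyclic δ-lactone should not form.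

Step 4
Reactants: 9 tert-butyl 6-[(2R)-2-hydroxypropyl]-2,4-dioxocyclohexane-1-carboxylate
Product: 10 tert-butyl 4-[(benzyloxy)methoxy]-6-[(2R)-2-hydroxypropyl]-2-oxocyclohex-3-ene-1-carboxylate
Conditions: BOMCl (1.05 equiv), i-Pr2NEt (1.1 equiv), CH2Cl2, −40 → 0 °C
Reagents that add atoms: benzyl chloromethyl ether (BOMCl), ClCOCc1ccccc1
Why: O-Alkylation of a 1,3-dione enolate by a chloromethyl ether, a hard electrophile that goes to oxygen, not carbon. The amine deprotonates only the dione (pKa about 5), so the secondary alcohol stays free, and the less hindered O4, remote from the tert-butyl ester, should react, leaving C1 a β-keto ester carbon. The vinylogous ester removes the acidic enol that would be acylated in step 12.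

Step 5
Reactants: 11 methyl 2,4-dihydroxy-6-methylbenzoate (methyl orsellinate)
Product: 12 methyl 2,4-bis(benzyloxy)-6-methylbenzoate
Conditions: BnBr (2.5 equiv), K2CO3, DMF, 60 °C
Reagents that add atoms: benzyl bromide, BrCc1ccccc1
Why: Williamson etherification of both phenols; warm DMF is needed for the hydrogen-bonded ortho hydroxyl.

Step 6
Reactants: 12 methyl 2,4-bis(benzyloxy)-6-methylbenzoate
Product: 13 2,4-bis(benzyloxy)-6-methylbenzoic acid
Conditions: KOH, DMSO/H2O, 100 °C; then aq. HCl
Reagents that add atoms: potassium hydroxide, [K+].[OH-]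
Why: Saponification of a di-ortho-substituted benzoate, which needs hydroxide in hot aqueous DMSO; aryl benzyl ethers are inert to base.

Step 7
Reactants: 13 2,4-bis(benzyloxy)-6-methylbenzoic acid; 14 tert-butyl (3S)-3-hydroxybutanoate
Product: 15 tert-butyl (3R)-3-{[2,4-bis(benzyloxy)-6-methylbenzoyl]oxy}butanoate
Conditions: PPh3, DIAD, toluene, 0 °C → rt
Reagents that add atoms: none
Why: Mitsunobu esterification: the hindered carboxylate is the nucleophile at the activated carbinol carbon, which avoids attack at the crowded carbonyl. SN2 inversion converts the S alcohol into the R ester.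

Step 8
Reactants: 15 tert-butyl (3R)-3-{[2,4-bis(benzyloxy)-6-methylbenzoyl]oxy}butanoate
Product: 16 (3R)-3-{[2,4-bis(benzyloxy)-6-methylbenzoyl]oxy}butanoic acid
Conditions: TFA/CH2Cl2 (1:4), 0 °C → rt
Reagents that add atoms: none
Why: Acidolysis of the tert-butyl ester by alkyl–oxygen cleavage. The aroyl ester, the benzyl ethers and the stereocentre are untouched, and no base is present to start β-elimination.

Step 9
Reactants: 17 1,3-bis(benzyloxy)-5-bromobenzene; 2 (R)-propylene oxide
Product: 19 (2R)-1-[3,5-bis(benzyloxy)phenyl]propan-2-ol, via arylmagnesium bromide 18 (not isolated)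
Conditions: Mg, THF, 40 °C; CuI (10 mol %), then 2, −30 → 0 °C; aq. NH4Cl
Reagents that add atoms: none
Why: CuI-catalysed opening of the epoxide by the aryl Grignard reagent at the CH2 terminus. The stereocentre of 2 is not involved, so 19 is R.

Step 10
Reactants: 19 (2R)-1-[3,5-bis(benzyloxy)phenyl]propan-2-ol; 20 2,2,6-trimethyl-4H-1,3-dioxin-4-one
Product: 22 (2R)-1-[3,5-bis(benzyloxy)phenyl]propan-2-yl 3-oxobutanoate, via acetylketene 21 (not isolated)
Conditions: 20 (1.5 equiv), xylenes, 140 °C
Reagents that add atoms: none
Why: Thermal retro-[4+2] of the dioxinone releases acetylketene, which the secondary alcohol captures under neutral conditions (acetoacetylation). No stereocentre is touched.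

Step 11
Reactants: 22 (2R)-1-[3,5-bis(benzyloxy)phenyl]propan-2-yl 3-oxobutanoate
Product: 23 (2R)-1-[3,5-bis(benzyloxy)phenyl]propan-2-yl (3R)-3-hydroxybutanoate
Conditions: H2 (30 bar), [RuCl(p-cymene)((R)-BINAP)]Cl (1 mol %), MeOH/CH2Cl2, 50 °C
Reagents that add atoms: none
Why: Noyori asymmetric hydrogenation of a β-keto ester; the (R)-BINAP catalyst sets the new carbinol as R under catalyst control, and the remote stereocentre in the alkoxy part should have little influence. The homogeneous catalyst does not hydrogenolyse aryl benzyl ethers.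

Step 12
Reactants: 10 tert-butyl 4-[(benzyloxy)methoxy]-6-[(2R)-2-hydroxypropyl]-2-oxocyclohex-3-ene-1-carboxylate; 16 (3R)-3-{[2,4-bis(benzyloxy)-6-methylbenzoyl]oxy}butanoic acid
Product: 24 tert-butyl 4-[(benzyloxy)methoxy]-6-[(2R)-2-{[(3R)-3-{[2,4-bis(benzyloxy)-6-methylbenzoyl]oxy}butanoyl]oxy}propyl]-2-oxocyclohex-3-ene-1-carboxylate
Conditions: EDC·HCl (1.3 equiv), DMAP (0.2 equiv), CH2Cl2, 0 °C → rt
Reagents that add atoms: none
Why: Steglich esterification of an unhindered aliphatic acid with a secondary alcohol, with retention at both carbinol centres. Catalytic DMAP at low temperature limits β-elimination of the activated β-aroyloxy acid, and the masked dione is inert.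

Step 13
Reactants: 24 tert-butyl ester from step 12; 23 (2R)-1-[3,5-bis(benzyloxy)phenyl]propan-2-yl (3R)-3-hydroxybutanoate
Product: 26 (2R)-1-[3,5-bis(benzyloxy)phenyl]propan-2-yl (3R)-3-({4-[(benzyloxy)methoxy]-6-[(2R)-2-{[(3R)-3-{[2,4-bis(benzyloxy)-6-methylbenzoyl]oxy}butanoyl]oxy}propyl]-2-oxocyclohex-3-ene-1-carbonyl}oxy)butanoate, via ring B acylketene 25 (not isolated)
Conditions: 23 (1.3 equiv), toluene, 110 °C, slow N2 stream to remove t-BuOH
Reagents that add atoms: none
Why: tert-Butyl β-keto esters lose tert-butanol on heating to give acylketenes, which alcohols capture (thermal ester exchange of the transacetoacetylation type). The C2 ketone of 24 can still enolise toward C1, and the medium is neutral, so both β-acyloxy esters should survive. The new bond forms at a ketene carbon, free of the crowding that blocks acylation by the aromatic acid.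

Step 14
Reactants: 26 dihydro ring B tetraester from step 13
Product: 27 (2R)-1-[3,5-bis(benzyloxy)phenyl]propan-2-yl (3R)-3-({4-[(benzyloxy)methoxy]-2-hydroxy-6-[(2R)-2-{[(3R)-3-{[2,4-bis(benzyloxy)-6-methylbenzoyl]oxy}butanoyl]oxy}propyl]benzoyl}oxy)butanoate
Conditions: DDQ (1.2 equiv), 1,4-dioxane, 80 °C
Reagents that add atoms: none
Why: DDQ dehydrogenation of a cyclohexenone β-keto ester: hydride abstraction from C6 of the dienol gives a cation stabilised by both ring oxygens, and loss of the C5 proton with tautomerisation gives the salicylate. Aryl benzyl ethers and the benzylic CH2 groups of meta-oxygenated rings are poor hydride donors.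

Step 15
Reactants: 27 protected hansforester A from step 14
Product: 28 hansforester A
Conditions: H2 (1 atm), Pd/C (10 wt %), EtOAc/EtOH, rt
Reagents that add atoms: none
Why: Hydrogenolysis cleaves the four aryl benzyl ethers and the benzyl group of the benzyloxymethyl ether, whose hemiformal then loses formaldehyde. The medium is neutral and none of the esters is benzylic, so the four esters and the four stereocentres should be untouched.

## Compound list

1 | ethyl propiolate | C#CC(=O)OCC | starting material
2 | (R)-propylene oxide | C[C@@H]1CO1 | starting material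
3 | ethyl 3-lithiopropiolate | [Li]C#CC(=O)OCC | intermediate
4 | ethyl (R)-5-hydroxyhex-2-ynoate | CCOC(=O)C#CC[C@@H](C)O | intermediate
5 | ethyl (R,Z)-5-hydroxyhex-2-enoate | CCOC(=O)/C=C\C[C@@H](C)O | intermediate
6 | (R)-6-methyl-5,6-dihydro-2H-pyran-2-one | O=C1C=CC[C@@H](C)O1 | intermediate
7 | tert-butyl acetoacetate | CC(=O)CC(=O)OC(C)(C)C | starting material
8 | tert-butyl 2-[(2R)-2-methyl-6-oxooxan-4-yl]-3-oxobutanoate (mixture at the two new centres) | CC(=O)C(C(=O)OC(C)(C)C)C1CC(=O)O[C@H](C)C1 | intermediate
9 | tert-butyl 6-[(2R)-2-hydroxypropyl]-2,4-dioxocyclohexane-1-carboxylate | C[C@@H](O)CC1CC(=O)CC(=O)C1C(=O)OC(C)(C)C | intermediate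
10 | tert-butyl 4-[(benzyloxy)methoxy]-6-[(2R)-2-hydroxypropyl]-2-oxocyclohex-3-ene-1-carboxylate | C[C@@H](O)CC1CC(OCOCc2ccccc2)=CC(=O)C1C(=O)OC(C)(C)C | intermediate
11 | methyl 2,4-dihydroxy-6-methylbenzoate | COC(=O)c1c(C)cc(O)cc1O | starting material
12 | methyl 2,4-bis(benzyloxy)-6-methylbenzoate | COC(=O)c1c(C)cc(OCc2ccccc2)cc1OCc1ccccc1 | intermediate
13 | 2,4-bis(benzyloxy)-6-methylbenzoic acid | Cc1cc(OCc2ccccc2)cc(OCc2ccccc2)c1C(=O)O | intermediate
14 | tert-butyl (3S)-3-hydroxybutanoate | C[C@H](O)CC(=O)OC(C)(C)C | starting material
15 | tert-butyl (3R)-3-{[2,4-bis(benzyloxy)-6-methylbenzoyl]oxy}butanoate | Cc1cc(OCc2ccccc2)cc(OCc2ccccc2)c1C(=O)O[C@H](C)CC(=O)OC(C)(C)C | intermediate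
16 | (3R)-3-{[2,4-bis(benzyloxy)-6-methylbenzoyl]oxy}butanoic acid | Cc1cc(OCc2ccccc2)cc(OCc2ccccc2)c1C(=O)O[C@H](C)CC(=O)O | intermediate
17 | 1,3-bis(benzyloxy)-5-bromobenzene | Brc1cc(OCc2ccccc2)cc(OCc2ccccc2)c1 | starting material
18 | [3,5-bis(benzyloxy)phenyl]magnesium bromide | Br[Mg]c1cc(OCc2ccccc2)cc(OCc2ccccc2)c1 | intermediate
19 | (2R)-1-[3,5-bis(benzyloxy)phenyl]propan-2-ol | C[C@@H](O)Cc1cc(OCc2ccccc2)cc(OCc2ccccc2)c1 | intermediate
20 | 2,2,6-trimethyl-4H-1,3-dioxin-4-one | CC1=CC(=O)OC(C)(C)O1 | starting material
21 | acetylketene | CC(=O)C=C=O | intermediate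
22 | (2R)-1-[3,5-bis(benzyloxy)phenyl]propan-2-yl 3-oxobutanoate | CC(=O)CC(=O)O[C@H](C)Cc1cc(OCc2ccccc2)cc(OCc2ccccc2)c1 | intermediate
23 | (2R)-1-[3,5-bis(benzyloxy)phenyl]propan-2-yl (3R)-3-hydroxybutanoate | C[C@@H](O)CC(=O)O[C@H](C)Cc1cc(OCc2ccccc2)cc(OCc2ccccc2)c1 | intermediate
24 | tert-butyl 4-[(benzyloxy)methoxy]-6-[(2R)-2-{[(3R)-3-{[2,4-bis(benzyloxy)-6-methylbenzoyl]oxy}butanoyl]oxy}propyl]-2-oxocyclohex-3-ene-1-carboxylate | Cc1cc(OCc2ccccc2)cc(OCc2ccccc2)c1C(=O)O[C@H](C)CC(=O)O[C@H](C)CC1CC(OCOCc2ccccc2)=CC(=O)C1C(=O)OC(C)(C)C | intermediate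
25 | (2R)-1-{5-[(benzyloxy)methoxy]-3-oxo-2-(oxomethylidene)cyclohex-4-en-1-yl}propan-2-yl (3R)-3-{[2,4-bis(benzyloxy)-6-methylbenzoyl]oxy}butanoate | Cc1cc(OCc2ccccc2)cc(OCc2ccccc2)c1C(=O)O[C@H](C)CC(=O)O[C@H](C)CC1CC(OCOCc2ccccc2)=CC(=O)C1=C=O | intermediate
26 | (2R)-1-[3,5-bis(benzyloxy)phenyl]propan-2-yl (3R)-3-({4-[(benzyloxy)methoxy]-6-[(2R)-2-{[(3R)-3-{[2,4-bis(benzyloxy)-6-methylbenzoyl]oxy}butanoyl]oxy}propyl]-2-oxocyclohex-3-ene-1-carbonyl}oxy)butanoate | Cc1cc(OCc2ccccc2)cc(OCc2ccccc2)c1C(=O)O[C@H](C)CC(=O)O[C@H](C)CC1CC(OCOCc2ccccc2)=CC(=O)C1C(=O)O[C@H](C)CC(=O)O[C@H](C)Cc1cc(OCc2ccccc2)cc(OCc2ccccc2)c1 | intermediate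
27 | (2R)-1-[3,5-bis(benzyloxy)phenyl]propan-2-yl (3R)-3-({4-[(benzyloxy)methoxy]-2-hydroxy-6-[(2R)-2-{[(3R)-3-{[2,4-bis(benzyloxy)-6-methylbenzoyl]oxy}butanoyl]oxy}propyl]benzoyl}oxy)butanoate | Cc1cc(OCc2ccccc2)cc(OCc2ccccc2)c1C(=O)O[C@H](C)CC(=O)O[C@H](C)Cc1cc(OCOCc2ccccc2)cc(O)c1C(=O)O[C@H](C)CC(=O)O[C@H](C)Cc1cc(OCc2ccccc2)cc(OCc2ccccc2)c1 | intermediate
28 | hansforester A, (2R)-1-(3,5-dihydroxyphenyl)propan-2-yl (3R)-3-({2,4-dihydroxy-6-[(2R)-2-{[(3R)-3-[(2,4-dihydroxy-6-methylbenzoyl)oxy]butanoyl]oxy}propyl]benzoyl}oxy)butanoate | Cc1cc(O)cc(O)c1C(=O)O[C@H](C)CC(=O)O[C@H](C)Cc1cc(O)cc(O)c1C(=O)O[C@H](C)CC(=O)O[C@H](C)Cc1cc(O)cc(O)c1 | target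

## Step count and least certain steps

Total: 15 steps. Longest linear sequence: 8 steps (steps 1–4 and 12–15 from ethyl propiolate; the ring A branch, steps 5–8 and 12–15, is equally long).

**Step 3 (key step).** The likely failures are base-induced opening of lactone 6 to the dienoate by γ-deprotonation and loss of the ring oxygen, or stalling at adduct 8 because too little acetyl-methyl enolate forms. The fallback returns to the acyclic form of the annulation; it sets out from 4 and comes back at 9. Silylation of 4 (TBSCl, imidazole) would give ethyl (R)-5-[(tert-butyldimethylsilyl)oxy]hex-2-ynoate F1. Lindlar semihydrogenation would give ethyl (R,Z)-5-[(tert-butyldimethylsilyl)oxy]hex-2-enoate F2, which cannot lactonise. F2 and 7 with NaOC(CH3)3 in t-BuOH should undergo the Michael–Dieckmann annulation to tert-butyl 6-[(2R)-2-{[tert-butyl(dimethyl)silyl]oxy}propyl]-2,4-dioxocyclohexane-1-carboxylate F3, and HF·pyridine would free the carbinol to give 9.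

**Step 13.** The likely failure is slow ketene formation, because the C2 ketone is part of a vinylogous ester and enolises less toward C1; long heating then invites ketene dimerisation or loss of the ester group by decarboxylation. The fallback makes the ring B ester at the aromatic stage by carboxylate alkylation; it sets out from 24 and comes back at 28. DDQ as in step 14 would aromatise 24 to tert-butyl 4-[(benzyloxy)methoxy]-2-hydroxy-6-[(2R)-2-{[(3R)-3-{[2,4-bis(benzyloxy)-6-methylbenzoyl]oxy}butanoyl]oxy}propyl]benzoate F4. Cold TFA would remove the tert-butyl group and the acetal to give the ring B dihydroxy acid F5. Mitsunobu esterification of F5 with (2R)-1-[3,5-bis(benzyloxy)phenyl]propan-2-yl (3S)-3-hydroxybutanoate F6, obtained from 22 as in step 11 but with the (S)-BINAP catalyst, would form the ring B ester with inversion and give the tetrabenzyl ether of hansforester A F7. Hydrogenolysis as in step 15 would give 28.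

**Step 14.** The likely failures are oxidation at the wrong site (hydride abstraction from a benzylic ether, or addition of the electron-rich enol ether carbon C3 to the quinone) and incomplete conversion. The fallback replaces hydride abstraction by selenoxide elimination; it sets out from 26 and comes back at 27. PhSeCl and pyridine in CH2Cl2 would selenenylate the β-keto ester carbon C1 to give the 1-(phenylselanyl) derivative of 26 F8. H2O2 at 0 °C would oxidise it to the selenoxide, whose syn-elimination toward C6–H and tautomerisation would give 27.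

**Step 4.** The likely failure is poor site selectivity between the two enolate oxygens (O2 against O4), with some alkylation at C3; the O2 isomer cannot form the acylketene of step 13. The fallback forms the enol ether under thermodynamic control; it sets out from 9 and comes back at 28. Benzyl alcohol with catalytic camphorsulfonic acid and azeotropic removal of water at 50 °C under reduced pressure should give the more stable tert-butyl 4-(benzyloxy)-6-[(2R)-2-hydroxypropyl]-2-oxocyclohex-3-ene-1-carboxylate F9. Steps 12 to 14 applied to F9 would give in turn its side-chain ester with 16 F10, the derived acylketene F11, the ring B ester of 23 F12 and the pentabenzyl ether of hansforester A F13. The hydrogenolysis of step 15 would then give 28 without release of formaldehyde.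

**Step 7.** The likely failure is dehydration of the β-hydroxy ester to the crotonate by elimination from the alkoxyphosphonium intermediate. The fallback acylates with retention; it sets out from 13 and comes back at 15. Oxalyl chloride with catalytic DMF would convert 13 into 2,4-bis(benzyloxy)-6-methylbenzoyl chloride F14. Its reaction with purchased tert-butyl (3R)-3-hydroxybutanoate F15 in warm pyridine with DMAP, as in the formation of mesitoate esters, would give 15.

## Further compounds

F1 | step 3 | ethyl (R)-5-[(tert-butyldimethylsilyl)oxy]hex-2-ynoate | CCOC(=O)C#CC[C@@H](C)O[Si](C)(C)C(C)(C)C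
F2 | step 3 | ethyl (R,Z)-5-[(tert-butyldimethylsilyl)oxy]hex-2-enoate | CCOC(=O)/C=C\C[C@@H](C)O[Si](C)(C)C(C)(C)C
F3 | step 3 | tert-butyl 6-[(2R)-2-{[tert-butyl(dimethyl)silyl]oxy}propyl]-2,4-dioxocyclohexane-1-carboxylate | C[C@@H](O[Si](C)(C)C(C)(C)C)CC1CC(=O)CC(=O)C1C(=O)OC(C)(C)C
F4 | step 13 | tert-butyl 4-[(benzyloxy)methoxy]-2-hydroxy-6-[(2R)-2-{[(3R)-3-{[2,4-bis(benzyloxy)-6-methylbenzoyl]oxy}butanoyl]oxy}propyl]benzoate | Cc1cc(OCc2ccccc2)cc(OCc2ccccc2)c1C(=O)O[C@H](C)CC(=O)O[C@H](C)Cc1cc(OCOCc2ccccc2)cc(O)c1C(=O)OC(C)(C)C
F5 | step 13 | 2,4-dihydroxy-6-[(2R)-2-{[(3R)-3-{[2,4-bis(benzyloxy)-6-methylbenzoyl]oxy}butanoyl]oxy}propyl]benzoic acid | Cc1cc(OCc2ccccc2)cc(OCc2ccccc2)c1C(=O)O[C@H](C)CC(=O)O[C@H](C)Cc1cc(O)cc(O)c1C(=O)O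
F6 | step 13 | (2R)-1-[3,5-bis(benzyloxy)phenyl]propan-2-yl (3S)-3-hydroxybutanoate | C[C@H](O)CC(=O)O[C@H](C)Cc1cc(OCc2ccccc2)cc(OCc2ccccc2)c1
F7 | step 13 | (2R)-1-[3,5-bis(benzyloxy)phenyl]propan-2-yl (3R)-3-({2,4-dihydroxy-6-[(2R)-2-{[(3R)-3-{[2,4-bis(benzyloxy)-6-methylbenzoyl]oxy}butanoyl]oxy}propyl]benzoyl}oxy)butanoate | Cc1cc(OCc2ccccc2)cc(OCc2ccccc2)c1C(=O)O[C@H](C)CC(=O)O[C@H](C)Cc1cc(O)cc(O)c1C(=O)O[C@H](C)CC(=O)O[C@H](C)Cc1cc(OCc2ccccc2)cc(OCc2ccccc2)c1
F8 | step 14 | (2R)-1-[3,5-bis(benzyloxy)phenyl]propan-2-yl (3R)-3-({4-[(benzyloxy)methoxy]-6-[(2R)-2-{[(3R)-3-{[2,4-bis(benzyloxy)-6-methylbenzoyl]oxy}butanoyl]oxy}propyl]-2-oxo-1-(phenylselanyl)cyclohex-3-ene-1-carbonyl}oxy)butanoate | Cc1cc(OCc2ccccc2)cc(OCc2ccccc2)c1C(=O)O[C@H](C)CC(=O)O[C@H](C)CC1CC(OCOCc2ccccc2)=CC(=O)C1([Se]c2ccccc2)C(=O)O[C@H](C)CC(=O)O[C@H](C)Cc1cc(OCc2ccccc2)cc(OCc2ccccc2)c1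
F9 | step 4 | tert-butyl 4-(benzyloxy)-6-[(2R)-2-hydroxypropyl]-2-oxocyclohex-3-ene-1-carboxylate | C[C@@H](O)CC1CC(OCc2ccccc2)=CC(=O)C1C(=O)OC(C)(C)C
F10 | step 4 | tert-butyl 4-(benzyloxy)-6-[(2R)-2-{[(3R)-3-{[2,4-bis(benzyloxy)-6-methylbenzoyl]oxy}butanoyl]oxy}propyl]-2-oxocyclohex-3-ene-1-carboxylate | Cc1cc(OCc2ccccc2)cc(OCc2ccccc2)c1C(=O)O[C@H](C)CC(=O)O[C@H](C)CC1CC(OCc2ccccc2)=CC(=O)C1C(=O)OC(C)(C)C
F11 | step 4 | (2R)-1-[5-(benzyloxy)-3-oxo-2-(oxomethylidene)cyclohex-4-en-1-yl]propan-2-yl (3R)-3-{[2,4-bis(benzyloxy)-6-methylbenzoyl]oxy}butanoate | Cc1cc(OCc2ccccc2)cc(OCc2ccccc2)c1C(=O)O[C@H](C)CC(=O)O[C@H](C)CC1CC(OCc2ccccc2)=CC(=O)C1=C=O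
F12 | step 4 | (2R)-1-[3,5-bis(benzyloxy)phenyl]propan-2-yl (3R)-3-({4-(benzyloxy)-6-[(2R)-2-{[(3R)-3-{[2,4-bis(benzyloxy)-6-methylbenzoyl]oxy}butanoyl]oxy}propyl]-2-oxocyclohex-3-ene-1-carbonyl}oxy)butanoate | Cc1cc(OCc2ccccc2)cc(OCc2ccccc2)c1C(=O)O[C@H](C)CC(=O)O[C@H](C)CC1CC(OCc2ccccc2)=CC(=O)C1C(=O)O[C@H](C)CC(=O)O[C@H](C)Cc1cc(OCc2ccccc2)cc(OCc2ccccc2)c1
F13 | step 4 | (2R)-1-[3,5-bis(benzyloxy)phenyl]propan-2-yl (3R)-3-({4-(benzyloxy)-2-hydroxy-6-[(2R)-2-{[(3R)-3-{[2,4-bis(benzyloxy)-6-methylbenzoyl]oxy}butanoyl]oxy}propyl]benzoyl}oxy)butanoate | Cc1cc(OCc2ccccc2)cc(OCc2ccccc2)c1C(=O)O[C@H](C)CC(=O)O[C@H](C)Cc1cc(OCc2ccccc2)cc(O)c1C(=O)O[C@H](C)CC(=O)O[C@H](C)Cc1cc(OCc2ccccc2)cc(OCc2ccccc2)c1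
F14 | step 7 | 2,4-bis(benzyloxy)-6-methylbenzoyl chloride | Cc1cc(OCc2ccccc2)cc(OCc2ccccc2)c1C(=O)Cl
F15 | step 7 | tert-butyl (3R)-3-hydroxybutanoate | C[C@@H](O)CC(=O)OC(C)(C)C
A1 | alternative 1 | (R)-6,8-dimethoxy-3-methylisochroman-1-one | COc1cc(OC)c2C(=O)O[C@H](C)Cc2c1
A2 | alternative 1 | 2,4-dimethoxybenzoic acid | COc1ccc(C(=O)O)c(OC)c1
A3 | alternative 2 | hansforester A hexaacetate | Cc1cc(OC(C)=O)cc(OC(C)=O)c1C(=O)O[C@H](C)CC(=O)O[C@H](C)Cc1cc(OC(C)=O)cc(OC(C)=O)c1C(=O)O[C@H](C)CC(=O)O[C@H](C)Cc1cc(OC(C)=O)cc(OC(C)=O)c1
A4 | alternative 2 | diketone analogue of A3 lacking the ester oxygens on the ring B and ring C carbinol carbons | Cc1cc(OC(C)=O)cc(OC(C)=O)c1C(=O)O[C@H](C)CC(=O)[C@H](C)Cc1cc(OC(C)=O)cc(OC(C)=O)c1C(=O)O[C@H](C)CC(=O)[C@H](C)Cc1cc(OC(C)=O)cc(OC(C)=O)c1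
A5 | alternative 3 | hansforester A with rings B and C as benzyl ethers | Cc1cc(O)cc(O)c1C(=O)O[C@H](C)CC(=O)O[C@H](C)Cc1cc(OCc2ccccc2)cc(OCc2ccccc2)c1C(=O)O[C@H](C)CC(=O)O[C@H](C)Cc1cc(OCc2ccccc2)cc(OCc2ccccc2)c1
A6 | alternative 3 | 3,5,7-trioxooctanoate ester of the benzyl-protected ring B–ring C alcohol | CC(=O)CC(=O)CC(=O)CC(=O)O[C@H](C)CC(=O)O[C@H](C)Cc1cc(OCc2ccccc2)cc(OCc2ccccc2)c1C(=O)O[C@H](C)CC(=O)O[C@H](C)Cc1cc(OCc2ccccc2)cc(OCc2ccccc2)c1
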